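**Retrosynthetic overview**

1. Target 24 ⇐ Vilsmeier–Haack double formylation of dihydroxychroman 22. The dihydropyran ring of 22 ⇐ hetero-Diels–Alder reaction of an o-quinone methide (from carbonate 16 and isobutylmagnesium bromide) with silyl enol ether 13, then dehydrogenation and ionic hydrogenation (steps 10–11), which deliver H-3a′ and H-9′ from the convex face.
2. 13 ⇐ spiro[4.5]dec-6-en-1-one 12 ⇐ cyclohexenone 7 by a net 1,3-transposition (conjugate reduction, enol triflate, Pd/formate). The C-6=C-7 alkene and C-8 methylene of the target ring are thus the reduced form of a C-6 ketone with a C-7=C-8 double bond.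
3. Key disconnection of 7: the C-7–C-8 bond (isopropyl-bearing ring carbon to its ring CH2 neighbour) by intramolecular aldol condensation, preceded in the same flask by a catalytic asymmetric Michael addition that makes C-5–C-10. 7 ⇐ 2-(3-methylbutanoyl)cyclopentanone 4 + (E)-but-2-enal 5.
4. Enabling feature: the spiro carbon C-5 lies between C-1 (later the ether CH of the cyclopentane) and C-6 (later the vinylic CH of the cyclohexene). With both as carbonyls, C-5 is the nucleophilic carbon of a 1,3-diketone, C-7 is an enolisable α-carbon and C-8 is the aldehyde carbon of a 1,5-keto aldehyde.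
5. Ring order: cyclopentane (bought) → spiro cyclohexene (step 2) → dihydropyran (step 9); the benzene ring is bought and formylated last.

Key step: step 2

Remark: 9, 11 and 12 are carried as mixtures of epimers at C-2 (that centre becomes trigonal in step 6); tricyclic compounds are numbered as spiro[cyclohex-2-ene-1,3′-cyclopenta[b]chromenes] (O-4′, ring-fusion carbons C-3a′ and C-9a′, benzylic C-9′).

Step 1
Reactants: 1 1-(cyclopent-1-en-1-yl)pyrrolidine; 2 3-methylbutanoyl chloride
Product: 4 2-(3-methylbutanoyl)cyclopentan-1-one, via acyl enamine 3 (not isolated)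
Conditions: Et3N, CH2Cl2, 0 °C → rt; then 2 M HCl, H2O, rt
Reagents that add atoms: water (O)
Why: Stork enamine acylation: the nucleophilic β-carbon of the enamine attacks the acid chloride and aqueous acid hydrolyses the vinylogous amide to the 1,3-diketone, whose C-2 centre is labile (enol) and needs no control.

Step 2
Reactants: 4 2-(3-methylbutanoyl)cyclopentan-1-one; 5 (E)-but-2-enal
Product: 7 (5S,10R)-10-methyl-7-(propan-2-yl)spiro[4.5]dec-7-ene-1,6-dione, via Michael adduct 6 (not isolated)
Conditions: (S)-2-[diphenyl(trimethylsilyloxy)methyl]pyrrolidine (10 mol %), PhCO2H (10 mol %), toluene, 0 °C → rt; then TsOH·H2O (0.3 equiv), 4 Å MS, 80 °C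
Reagents that add atoms: none
Why: The secondary amine converts 5 into an E-iminium ion whose β-carbon is attacked by the doubly activated C-2 of the enol of 4, giving 6 with the quaternary carbon in place; the added acid then enolises the isovaleryl ketone toward its CH2, this enol adds to the pendant aldehyde, and loss of water gives the conjugated enone. The closest known reaction type is the amine-catalysed Michael/aldol (Robinson-type) annulation of β-dicarbonyl compounds with enals, used here as a spiro-annulation. The six-membered ring closes in a 6-(enolendo)-exo-trig aldol mode by forming the bond between the isopropyl-bearing carbon (C-7) and the former aldehyde carbon (C-8). C-10 is set by the catalyst, whose diphenyl(silyloxy)methyl group shields one face of the iminium ion so that the nucleophile adds to the Re face of the β-carbon. C-5 is set relative to C-10 in an open transition state in which the iminium chain lies between the two carbonyl groups of the enol and the β-methyl group sits over the flat cyclopentanone sector, not over the sector flanked by the isobutyl chain. The step needs aldol closure from the acyl CH2 and not from the ring CH2 (C-2): that alternative gives a bicyclo[3.2.1]octanol that cannot dehydrate to a bridgehead alkene, so it should revert, and dehydration funnels the material to 7.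

Step 3
Reactants: 7 (5S,10R)-10-methyl-7-(propan-2-yl)spiro[4.5]dec-7-ene-1,6-dione
Product: 9 (5S,10R)-2,10-dimethyl-7-(propan-2-yl)spiro[4.5]dec-7-ene-1,6-dione (C-2 epimers), via lithium enolate 8 (not isolated)
Conditions: LiN(iPr)2 (1.05 equiv), THF, −78 °C; MeI, −78 → −30 °C
Reagents that add atoms: iodomethane (CI)
Why: Kinetic enolate alkylation: the amide base removes a proton from C-2, the only unhindered α-CH2 of the cyclopentanone (the enone has no α′-hydrogen and its γ-deprotonation is slower at −78 °C), and the enolate is C-methylated; the new centre is formed unselectively and is erased in step 6.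

Step 4
Reactants: 9 (5S,10R)-2,10-dimethyl-7-(propan-2-yl)spiro[4.5]dec-7-ene-1,6-dione (C-2 epimers)
Product: 11 (5R,10R)-2,10-dimethyl-1-oxo-7-(propan-2-yl)spiro[4.5]dec-6-en-6-yl trifluoromethanesulfonate (C-2 epimers), via lithium enolate 10 (not isolated)
Conditions: LiBH(s-Bu)3 (1.05 equiv), THF, −78 °C; then 2-[N,N-bis(trifluoromethanesulfonyl)amino]-5-chloropyridine, −78 → 0 °C
Reagents that add atoms: 2-[N,N-bis(trifluoromethanesulfonyl)amino]-5-chloropyridine (O=S(=O)(N(c1ccc(Cl)cn1)S(=O)(=O)C(F)(F)F)C(F)(F)F)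
Why: Conjugate reduction–enolate triflation: the bulky hydride adds to the β-carbon C-8 of the enone, whose carbonyl is shielded by the spiro carbon, and the regiodefined lithium enolate is O-sulfonylated, which moves the double bond to C-6=C-7 and makes C-8 a CH2 group without creating a stereocentre; the cyclopentanone, flanked by a quaternary and a tertiary carbon, should not compete for one equivalent of hydride at −78 °C.

Step 5
Reactants: 11 (5R,10R)-2,10-dimethyl-1-oxo-7-(propan-2-yl)spiro[4.5]dec-6-en-6-yl trifluoromethanesulfonate (C-2 epimers)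
Product: 12 (5R,10R)-2,10-dimethyl-7-(propan-2-yl)spiro[4.5]dec-6-en-1-one (C-2 epimers)
Conditions: Pd(OAc)2 (5 mol %), PPh3, HCO2H, Bu3N, DMF, 60 °C
Reagents that add atoms: none
Why: Palladium-catalysed formate reduction of an enol triflate (oxidative addition, formate exchange, loss of CO2, C–H reductive elimination) replaces the sulfonate by hydrogen without moving the C-6=C-7 double bond.

Step 6
Reactants: 12 (5R,10R)-2,10-dimethyl-7-(propan-2-yl)spiro[4.5]dec-6-en-1-one (C-2 epimers)
Product: 13 tert-butyl{[(5R,10R)-2,10-dimethyl-7-(propan-2-yl)spiro[4.5]deca-1,6-dien-1-yl]oxy}dimethylsilane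
Conditions: TBSOTf, Et3N, CH2Cl2, 0 °C → rt
Reagents that add atoms: tert-butyldimethylsilyl trifluoromethanesulfonate (CC(C)(C)[Si](C)(C)OS(=O)(=O)C(F)(F)F)
Why: Soft enolisation and O-silylation: only C-2 carries an α-hydrogen (C-5 is quaternary), so both C-2 epimers of 12 converge on the single tetrasubstituted silyl enol ether.

Step 7
Reactants: 14 2,4,6-trihydroxybenzaldehyde
Product: 15 2-hydroxy-4,6-bis(methoxymethoxy)benzaldehyde
Conditions: MOMCl (2.1 equiv), iPr2NEt, CH2Cl2, 0 °C
Reagents that add atoms: chloromethyl methyl ether (COCCl)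
Why: Williamson-type O-alkylation: the para and one ortho hydroxyl group are alkylated while the remaining ortho hydroxyl group, deactivated by its hydrogen bond to the formyl group, stays free.

Step 8
Reactants: 15 2-hydroxy-4,6-bis(methoxymethoxy)benzaldehyde
Product: 16 tert-butyl 2-formyl-3,5-bis(methoxymethoxy)phenyl carbonate
Conditions: Boc2O, iPr2NEt, DMAP (5 mol %), THF, rt
Reagents that add atoms: di-tert-butyl dicarbonate (CC(C)(C)OC(=O)OC(=O)OC(C)(C)C)
Why: DMAP-catalysed O-acylation of the chelated phenol gives the aryl tert-butyl carbonate that later serves as the internal leaving group for quinone methide generation.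

Step 9
Reactants: 13 tert-butyl{[(5R,10R)-2,10-dimethyl-7-(propan-2-yl)spiro[4.5]deca-1,6-dien-1-yl]oxy}dimethylsilane; 16 tert-butyl 2-formyl-3,5-bis(methoxymethoxy)phenyl carbonate; 17 isobutylmagnesium bromide
Product: 19 tert-butyl{[(1R,3a′R,6R,9′S,9a′R)-6′,8′-bis(methoxymethoxy)-6,9a′-dimethyl-9′-(2-methylpropyl)-3-(propan-2-yl)-1′,2′,9′,9a′-tetrahydro-3a′H-spiro[cyclohex-2-ene-1,3′-cyclopenta[b]chromen]-3a′-yl]oxy}dimethylsilane (isobutyl cis to the 9a′-methyl group), via o-quinone methide 18 (not isolated)
Conditions: 16 (1.5 equiv), iBuMgBr (1.55 equiv), Et2O, −78 °C → rt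
Reagents that add atoms: none
Why: Grignard addition to the aldehyde of 16, transfer of the Boc group to the new alkoxide and loss of tert-butyl carbonate generate o-quinone methide 18, which undergoes an inverse-electron-demand hetero-Diels–Alder reaction with the silyl enol ether (its methyl-bearing C-2 bonds to the methide carbon, its siloxy carbon to oxygen) on the face opposite the C-10 methyl group, which lies over the C-1 side, so that the ether oxygen and C-9′ end cis to the vinylic carbon of the cyclohexene; the siloxy-endo approach of the E-quinone methide is expected to place the isobutyl group cis to the angular methyl group, which is corrected in steps 10 and 11.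

Step 10
Reactants: 19 silyl ketal cycloadduct (name as in step 9)
Product: 20 tert-butyl{[(1R,3a′S,6R,9a′R)-6′,8′-bis(methoxymethoxy)-6,9a′-dimethyl-9′-(2-methylpropylidene)-3-(propan-2-yl)-1′,2′,9′,9a′-tetrahydro-3a′H-spiro[cyclohex-2-ene-1,3′-cyclopenta[b]chromen]-3a′-yl]oxy}dimethylsilane (alkene geometry not controlled)
Conditions: DDQ (1.2 equiv), NaHCO3, 1,4-dioxane, 50 °C
Reagents that add atoms: none
Why: DDQ dehydrogenation of a chroman: hydride abstraction from the benzylic C-9′–H, activated by the ortho and para oxygen atoms, gives a cation that can only lose a proton from the isobutyl CH2 (C-9a′ is quaternary), so the configuration at C-9′ is deliberately erased.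

Step 11
Reactants: 20 9′-(2-methylpropylidene) silyl ketal (name as in step 10)
Product: 22 (1R,3a′S,6R,9′S,9a′R)-6,9a′-dimethyl-9′-(2-methylpropyl)-3-(propan-2-yl)-1′,2′,9′,9a′-tetrahydro-3a′H-spiro[cyclohex-2-ene-1,3′-cyclopenta[b]chromene]-6′,8′-diol, via bis(methoxymethyl) ether 21 (not isolated)
Conditions: Et3SiH (6 equiv), CF3CO2H (10 equiv), CH2Cl2, −78 → −20 °C; then HCl (3 M), MeOH, 40 °C
Reagents that add atoms: none
Why: Ionic hydrogenation: the acid ionises the silyl ketal to the cyclic aryl-oxocarbenium ion and protonates the electron-rich styrene to the benzylic cation, and the silane delivers hydride to C-3a′ and C-9′ from the convex face of the cis-fused ring system (the face of the angular methyl group, away from the cyclopentane and spiro ring; a trans ring fusion is too strained), which places H-3a′ cis and the isobutyl group trans to the 9a′-methyl group; acidic methanol then removes the methoxymethyl ethers, and the low temperature should spare the isolated trisubstituted alkene.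

Step 12
Reactants: 22 (1R,3a′S,6R,9′S,9a′R)-6,9a′-dimethyl-9′-(2-methylpropyl)-3-(propan-2-yl)-1′,2′,9′,9a′-tetrahydro-3a′H-spiro[cyclohex-2-ene-1,3′-cyclopenta[b]chromene]-6′,8′-diol
Product: 24 (1R,3a′S,6R,9′S,9a′R)-6′,8′-dihydroxy-6,9a′-dimethyl-9′-(2-methylpropyl)-3-(propan-2-yl)-1′,2′,9′,9a′-tetrahydro-3a′H-spiro[cyclohex-2-ene-1,3′-cyclopenta[b]chromene]-5′,7′-dicarbaldehyde (target), via bis(iminium) salt 23 (not isolated)
Conditions: POCl3 (4 equiv), DMF, EtOAc, 0 °C → rt; then NaOAc, H2O, 60 °C
Reagents that add atoms: N,N-dimethylformamide (CN(C)C=O); water (O)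
Why: Vilsmeier–Haack formylation: the two free ring positions of the phloroglucinol-type arene, each ortho or para to three oxygen substituents, are attacked by the chloroiminium ion and the bis(iminium) salt is hydrolysed to the dialdehyde; no stereocentre is touched.

**Compound list**

1 | 1-(cyclopent-1-en-1-yl)pyrrolidine | C1CCN(C1)C2=CCCC2 | starting material
2 | 3-methylbutanoyl chloride | CC(C)CC(=O)Cl | starting material
3 | 3-methyl-1-[2-(pyrrolidin-1-yl)cyclopent-1-en-1-yl]butan-1-one (acyl enamine) | CC(C)CC(=O)C1=C(N2CCCC2)CCC1 | intermediate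
4 | 2-(3-methylbutanoyl)cyclopentan-1-one (racemic, enolisable C-2) | CC(C)CC(=O)C1CCCC1=O | intermediate
5 | (E)-but-2-enal | C/C=C/C=O | starting material
6 | (3R)-3-[(1S)-1-(3-methylbutanoyl)-2-oxocyclopentyl]butanal | O=C1CCC[C@]1(C(=O)CC(C)C)[C@H](C)CC=O | intermediate
7 | (5S,10R)-10-methyl-7-(propan-2-yl)spiro[4.5]dec-7-ene-1,6-dione | O=C2CCC[C@@]21C(=O)C(C(C)C)=CC[C@H]1C | intermediate
8 | lithium enolate of 7 (O-1, C-1=C-2) | [Li+].[O-]C2=CCC[C@@]21C(=O)C(C(C)C)=CC[C@H]1C | intermediate
9 | (5S,10R)-2,10-dimethyl-7-(propan-2-yl)spiro[4.5]dec-7-ene-1,6-dione (C-2 epimers) | O=C2C(C)CC[C@@]21C(=O)C(C(C)C)=CC[C@H]1C | intermediate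
10 | lithium enolate from conjugate reduction of 9 (O-6, C-6=C-7; C-2 epimers) | [Li+].O=C2C(C)CC[C@@]21C([O-])=C(C(C)C)CC[C@H]1C | intermediate
11 | (5R,10R)-2,10-dimethyl-1-oxo-7-(propan-2-yl)spiro[4.5]dec-6-en-6-yl trifluoromethanesulfonate (C-2 epimers) | O=C2C(C)CC[C@@]21C(OS(=O)(=O)C(F)(F)F)=C(C(C)C)CC[C@H]1C | intermediate
12 | (5R,10R)-2,10-dimethyl-7-(propan-2-yl)spiro[4.5]dec-6-en-1-one (C-2 epimers) | O=C2C(C)CC[C@@]21C=C(C(C)C)CC[C@H]1C | intermediate
13 | tert-butyl{[(5R,10R)-2,10-dimethyl-7-(propan-2-yl)spiro[4.5]deca-1,6-dien-1-yl]oxy}dimethylsilane | CC(C)(C)[Si](C)(C)OC2=C(C)CC[C@@]21C=C(C(C)C)CC[C@H]1C | intermediate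
14 | 2,4,6-trihydroxybenzaldehyde | O=Cc1c(O)cc(O)cc1O | starting material
15 | 2-hydroxy-4,6-bis(methoxymethoxy)benzaldehyde | COCOc1cc(O)c(C=O)c(OCOC)c1 | intermediate
16 | tert-butyl 2-formyl-3,5-bis(methoxymethoxy)phenyl carbonate | COCOc1cc(OC(=O)OC(C)(C)C)c(C=O)c(OCOC)c1 | intermediate
17 | isobutylmagnesium bromide | CC(C)C[Mg]Br | starting material
18 | 6-[(E)-3-methylbutylidene]-3,5-bis(methoxymethoxy)cyclohexa-2,4-dien-1-one (o-quinone methide) | CC(C)C/C=C1/C(=O)C=C(OCOC)C=C1OCOC | intermediate
19 | tert-butyl{[(1R,3a′R,6R,9′S,9a′R)-6′,8′-bis(methoxymethoxy)-6,9a′-dimethyl-9′-(2-methylpropyl)-3-(propan-2-yl)-1′,2′,9′,9a′-tetrahydro-3a′H-spiro[cyclohex-2-ene-1,3′-cyclopenta[b]chromen]-3a′-yl]oxy}dimethylsilane (isobutyl cis to 9a′-methyl; ether oxygen and C-9′ cis to the vinylic CH on the cyclopentane) | CC(C)C[C@H]1c2c(OCOC)cc(OCOC)cc2O[C@@]2(O[Si](C)(C)C(C)(C)C)[C@]1(C)CC[C@@]21C=C(C(C)C)CC[C@H]1C | intermediate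
20 | tert-butyl{[(1R,3a′S,6R,9a′R)-6′,8′-bis(methoxymethoxy)-6,9a′-dimethyl-9′-(2-methylpropylidene)-3-(propan-2-yl)-1′,2′,9′,9a′-tetrahydro-3a′H-spiro[cyclohex-2-ene-1,3′-cyclopenta[b]chromen]-3a′-yl]oxy}dimethylsilane (alkene geometry not controlled) | CC(C)C=C1c2c(OCOC)cc(OCOC)cc2O[C@@]2(O[Si](C)(C)C(C)(C)C)[C@]1(C)CC[C@@]21C=C(C(C)C)CC[C@H]1C | intermediate
21 | (1R,3a′S,6R,9′S,9a′R)-6′,8′-bis(methoxymethoxy)-6,9a′-dimethyl-9′-(2-methylpropyl)-3-(propan-2-yl)-1′,2′,9′,9a′-tetrahydro-3a′H-spiro[cyclohex-2-ene-1,3′-cyclopenta[b]chromene] (cis ring fusion; isobutyl trans to 9a′-methyl) | CC(C)C[C@@H]1c2c(OCOC)cc(OCOC)cc2O[C@H]2[C@]1(C)CC[C@@]21C=C(C(C)C)CC[C@H]1C | intermediate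
22 | (1R,3a′S,6R,9′S,9a′R)-6,9a′-dimethyl-9′-(2-methylpropyl)-3-(propan-2-yl)-1′,2′,9′,9a′-tetrahydro-3a′H-spiro[cyclohex-2-ene-1,3′-cyclopenta[b]chromene]-6′,8′-diol | CC(C)C[C@@H]1c2c(O)cc(O)cc2O[C@H]2[C@]1(C)CC[C@@]21C=C(C(C)C)CC[C@H]1C | intermediate
23 | 5′,7′-bis[(dimethyliminio)methyl] derivative of 22, dichloride (bis(iminium) salt) | CC(C)C[C@@H]1c2c(O)c(C=[N+](C)C)c(O)c(C=[N+](C)C)c2O[C@H]2[C@]1(C)CC[C@@]21C=C(C(C)C)CC[C@H]1C.[Cl-].[Cl-] | intermediate
24 | (1R,3a′S,6R,9′S,9a′R)-6′,8′-dihydroxy-6,9a′-dimethyl-9′-(2-methylpropyl)-3-(propan-2-yl)-1′,2′,9′,9a′-tetrahydro-3a′H-spiro[cyclohex-2-ene-1,3′-cyclopenta[b]chromene]-5′,7′-dicarbaldehyde | CC(C)C[C@@H]1c2c(O)c(C=O)c(O)c(C=O)c2O[C@H]2[C@]1(C)CC[C@@]21C=C(C(C)C)CC[C@H]1C | target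

**Step count and risks**

Total steps: 12. Longest linear sequence: 10 steps (steps 1–6 and 9–12; steps 7–8 prepare the arene partner).

Steps most likely to fail:

Step 2. The risk is poor diastereofacial control at the spiro carbon during the conjugate addition, or retro-Claisen cleavage of the non-enolisable 1,3-diketone in the acid stage. Fallback, setting out from 4: an iridium-catalysed, branched-selective asymmetric allylic alkylation with (E)-but-2-en-1-yl methyl carbonate ([Ir(cod)Cl]2, chiral phosphoramidite ligand, base, THF) should give (2S)-2-[(2R)-but-3-en-2-yl]-2-(3-methylbutanoyl)cyclopentan-1-one F1, with both centres now set at the metal–allyl stage. An aldehyde-selective Wacker-type oxidation of the vinyl group (PdCl2(PhCN)2, CuCl2, AgNO2, O2, t-BuOH/MeNO2) then gives aldehyde 6, where the route is rejoined at the TsOH stage of step 2.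

Step 9. The risk is that the hindered, tetrasubstituted silyl enol ether traps the quinone methide more slowly than the quinone methide oligomerises, or that silyl transfer competes with ring closure. Fallback, setting out from ketone 12: the lithium enolate (LiN(iPr)2, THF, −78 °C) is added to 18, generated separately from 16 and 17. Stepwise Michael addition of the small, planar enolate and hemiketalisation on work-up should give the 3a′-hydroxy analogue of 19, hemiketal F2 (C-9′ epimers). DDQ as in step 10 gives the 9′-(2-methylpropylidene) hemiketal F3, and Et3SiH/CF3CO2H followed by HCl/MeOH as in step 11 returns to 22.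

Step 10. The risk is slow hydride abstraction, because the benzylic hydrogen of 19 lies on the concave face, or over-oxidation at the allylic and isopropyl C–H bonds. Fallback, setting out from 19: reduction and deprotection are done first (Et3SiH, CF3CO2H, CH2Cl2, −78 → −20 °C; then HCl, MeOH) to give the 9′-epimer of 22, diol F4. Oxidation of its free para-phenol with Ag2O (benzene, rt) gives the p-quinone methide F5, in which C-9′ is trigonal. A 1,6-reduction with NaBH4 from the convex face returns to 22.

Further compounds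
F1 | step 2 | (2S)-2-[(2R)-but-3-en-2-yl]-2-(3-methylbutanoyl)cyclopentan-1-one | O=C1CCC[C@]1(C(=O)CC(C)C)[C@H](C)C=C
F2 | step 9 | 3a′-hydroxy analogue of 19 (hemiketal; C-9′ epimers; other centres as in 19) | CC(C)CC1c2c(OCOC)cc(OCOC)cc2O[C@@]2(O)[C@]1(C)CC[C@@]21C=C(C(C)C)CC[C@H]1C
F3 | step 9 | 3a′-hydroxy analogue of 20 (9′-(2-methylpropylidene) hemiketal; alkene geometry not controlled) | CC(C)C=C1c2c(OCOC)cc(OCOC)cc2O[C@@]2(O)[C@]1(C)CC[C@@]21C=C(C(C)C)CC[C@H]1C
F4 | step 10 | 9′-epimer of 22 (isobutyl cis to 9a′-methyl) | CC(C)C[C@H]1c2c(O)cc(O)cc2O[C@H]2[C@]1(C)CC[C@@]21C=C(C(C)C)CC[C@H]1C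
F5 | step 10 | p-quinone methide of 22 (C-9′=C-8a′, 6′-oxo, 8′-hydroxy) | CC(C)CC1=C2C(O)=CC(=O)C=C2O[C@H]2[C@]1(C)CC[C@@]21C=C(C(C)C)CC[C@H]1C
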